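## Structural features

The target is a flavonol in which benzo ring A is fused to the γ-pyranone ring C (O1, C2, C3, C4, C4a, C8a) and the catechol ring B is attached through the C2–C1' bond. Ring A is a phloroglucinol whose three oxygens have different fates: O1 is the ring oxygen, O5 is the hydroxyl hydrogen-bonded to the C4 carbonyl, and O7 is a free phenol. C8 carries a 1,1-dimethylallyl group, so a quaternary carbon sits between the oxygenated carbons C7 and C8a, while ring B carries a normal prenyl group at C5', ortho to the 4'-hydroxyl. There are no stereocentres and no stereogenic double bonds, so no stereocentres stand next to each other and the problems are regiochemistry and functional-group tolerance. The fragile groups are the two allyl side chains, each ortho to a phenol that adds to it under acid, and the free catechol and 3-hydroxy-enone, which oxidise in aerated base. The real difficulty is that a tertiary carbon cannot be attached cleanly to C8 of a finished phloroglucinol (crowding, C6/C8 ambiguity), and that the oxygen next to C8 must become O1. The key step uses this pattern directly: the alkyne brings C8 (already bonded to the quaternary carbon) and C8a with O1, the cyclobutenone brings C7, C6, C5 and C4a with O7 and O5, and the three oxygens emerge differently substituted.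

## Logic of the disconnections

**24 from 23.** The four aryl O–CH2 acetal bonds are cut last. Every phenol of 24 is then masked in 23 by one base-stable group that leaves in a single operation, so hydroxide and peroxide can be used earlier. The forward step must be mild enough that the phenols do not add to the two allyl groups.

**23 from 21 (through 22).** The O1–C2 bond and the C3–O bond are cut together. Ring C and the C3 oxygen then arise from open-chain 21 in one oxidative cyclisation that passes through 22. The forward step must close the six-membered ring at C2 and not a five-membered ring at C3, despite the acetal at C5.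

**21 from 17 and 20.** The C2=C3 bond is cut. This divides 21 into two fragments of similar size, 17 for ring A and 20 for ring B. The forward aldol condensation needs only base-stable protecting groups.

**20 from 19, and 19 from 18.** The aryl C5'–CH2 bond is cut, then the two catechol O–CH2 bonds. The bromine in 18 fixes the position, so no regiochemical question arises on ring B. The forward coupling must deliver the linear, not the branched, allyl isomer.

**17 from 16, 16 from 15, 15 from 13 (through 14).** The C3–C4 bond (methyl to carbonyl) and then the C4a–C4 bond are cut. In 13 both free ring positions are flanked by oxygen, and only a reaction delivered from the free O1–H can tell C4a from C6. The carbonyl carbon is therefore introduced by phenoxide-directed ortho-formylation through 14 and extended by one methyl nucleophile and an oxidation. The forward formylation must be strictly ortho.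

**13 from 12, and 12 from 11.** These are protecting-group changes at O7 and O1. O7 receives the same acetal as O5, because a silyl ether would not survive hydroxide later. O1 is then released as the only free phenol. The forward steps must work next to the quaternary carbon.

**11 from 7 and 4 (through 8, 9, 10).** The bonds C7–C8, C8a–C4a and C6–C7 are cut, which dismantles ring A completely. The quaternary carbon then comes from an open-chain building block and the three oxygens are differentiated from the outset. The forward step must control the orientation of a ketene–alkyne cycloaddition.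

**4 from 1 (through 2, 3).** The two bonds of C8, to the quaternary carbon and to C8a, are cut, together with the O–Si bond. A one-carbon insertion into the ester 1 with 1,2-shift of the tertiary alkyl group leads through 2 to 3. The forward step must tolerate a neopentyl-type ester and silylate at oxygen.

**7 from 5 and 6.** The O–CH2 bond is cut. The forward step is O-alkylation of a vinylogous acid and must avoid C-alkylation and hydrolysis.

## Other disconnections considered

Alternative 1: The cuts are C8–C(quaternary) and O1–C2. The precursor would be the 1,3-diketone A1. Its ring A ketone is flanked by an O-prenyl ether (the future O1) and an acetal, its central carbon already bears the C3 oxygen, and its far carbonyl carries ring B. On heating, an aromatic Claisen rearrangement would move the prenyl group to C8 with allylic inversion, creating the 1,1-dimethylallyl group. The released O1–H would then add to the ring B carbonyl and lose water, closing ring C and giving the pentakis-acetal A2, one deprotection from 24.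

- In its favour: a [3,3] shift is a classical way to make exactly this aryl–tertiary carbon bond. The oxygen that carried the prenyl group is necessarily the one next to C8, so O1 and O5 are told apart as securely as in the chosen plan (equal). The C3 oxygen is present from the start, so no oxidative ring closure with its five- versus six-membered ambiguity is needed (better). Ring A would be bought, so the longest linear sequence should be about three steps shorter (better).
- Against it: the rearrangement needs roughly 180–200 °C. A second [3,3] shift from C8 on to C6 can compete with enolisation. A 2-alkoxy-1,3-diketone carrying five acetals may cleave by retro-Claisen reaction, and cyclodehydration without acid may stop short.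
- Comparison: both plans rest on pericyclic steps. The alternative places its risk late, on material that already contains both halves. The chosen plan places it early, on small molecules, and forms no bond at the crowded carbon.

Alternative 2: The cut is C8–C8a. The precursor would be the pyranone A3, a 4-acetal-substituted pyran-2-one with the 2,2-dimethylbut-3-enyl chain at C6. Methoxide would open the lactone to the keto ester A4. The ketone enolate at the CH2 next to the quaternary carbon would then attack the ester carbon, and aromatisation would give the symmetric resorcinol A5.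

- In its favour: the quaternary carbon is again pre-formed in an open chain and O5 is marked from the start (equal to the chosen plan on both counts). No thermolysis, silicon chemistry or strained ring is needed and the reagents are cheap (better in practicality). In A5 the two free ring positions are equivalent, so the C4a/C6 question disappears (better on that point).
- Against it: the enolate required is the less acidic one, and it must attack through a carbon attached to the quaternary centre. The doubly activated CH2 of A4 is deprotonated first and leads nowhere. Methoxide can exchange the acetal oxygen substituent on the vinylogous ester by addition–elimination, which would erase the O5 protecting group. A3 needs a homologated acid and several steps. A5 has two equivalent hydroxyls, of which only one may be capped to reach 13.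
- Comparison: the route to 13 would be as long as or longer than steps 1–5, and the decisive step is less well founded mechanistically than a polarity-controlled cycloaddition.

Alternative 3: The cuts are the two carbon–carbon bonds from the quaternary carbon to a methyl and to the vinyl group. The precursor would be the aryl tert-butyl carbonate A6 of a bis-acetal ortho-hydroxyacetophenone. MeMgBr would add to the ketone, the carbonate group would move from the phenol oxygen to the new tertiary oxygen and leave, and the resulting ortho-quinone methide A7 would take up vinylmagnesium bromide at its exocyclic carbon to give A8. A8 is the same compound as 13, so everything after it is shared.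

- In its favour: ring A is bought. The oxygen that carried the carbonate is by construction the one next to the quaternary carbon (equal in oxygen differentiation). About three steps would replace steps 1–5 (clearly better in step economy).
- Against it: the ketone in A6 is flanked by two ortho substituents, so enolisation and attack at the carbonate compete with addition. A7 has two alkyl groups with α-hydrogens on its exocyclic carbon and can isomerise by [1,5]-hydrogen shift to the isopropenylphenol A9 faster than a second Grignard reagent creates a quaternary centre between two ortho oxygens.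
- Comparison: the chosen plan spends more steps but never forms a bond at the quaternary carbon on the ring. The alternative is shorter but concentrates steric and kinetic risk in that bond formation.

Key step: step 3

Remarks on the chemistry:
- Atom mapping of 7 and 4 through the pericyclic cascade leads to the connectivity of 11: hydroxyl carbon C7, silyloxy carbon C8a, acetal carbon C5.
- Assumption: 3-bromo-4,5-dihydroxybenzaldehyde 18 is bought as a catalogue compound, so the ring B bromine needs no regioselective halogenation.
- 9, 16 and 22 are racemates whose stereocentres disappear again.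

## Route

Step 1
Reactants: 1 methyl 2,2-dimethylbut-3-enoate
Product: 4 [(3,3-dimethylpent-4-en-1-yn-1-yl)oxy]tri(propan-2-yl)silane, via lithium dibromoenolate 2 (not isolated), via lithium ynolate 3 (not isolated)
Conditions: CH2Br2, lithium 2,2,6,6-tetramethylpiperidide (LiTMP), THF, −78 °C; n-BuLi, −78 °C to rt; i-Pr3SiCl, −78 °C to rt
Reagents that add atoms: dibromomethane, BrCBr; chlorotri(propan-2-yl)silane, CC(C)[Si](Cl)(C(C)C)C(C)C
Why: Kowalski ester homologation stopped at the ynolate: LiCHBr2 adds to the ester, the dibromo enolate 2 undergoes bromine–lithium exchange and the tertiary alkyl group shifts to the carbenoid carbon to give ynolate 3. The bulky silyl chloride reacts at oxygen, giving the siloxyalkyne.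

Step 2
Reactants: 5 cyclobutane-1,3-dione; 6 chloromethyl methyl ether
Product: 7 3-(methoxymethoxy)cyclobut-2-en-1-one
Conditions: i-Pr2NEt, CH2Cl2, 0 °C; rapid non-aqueous work-up, used at once
Reagents that add atoms: none
Why: The dione is a vinylogous acid (it exists as 3-hydroxycyclobutenone), and its ammonium enolate is O-alkylated by the hard, oxocarbenium-like chloromethyl ether to give the vinylogous ester. The product is moisture-sensitive and is not stored.

Step 3
Reactants: 7 3-(methoxymethoxy)cyclobut-2-en-1-one; 4 [(3,3-dimethylpent-4-en-1-yn-1-yl)oxy]tri(propan-2-yl)silane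
Product: 11 5-(methoxymethoxy)-2-(2-methylbut-3-en-2-yl)-3-[tri(propan-2-yl)silyloxy]phenol, via vinylketene 8 (not isolated), via vinylcyclobutenone 9 (not isolated), via dienylketene 10 (not isolated)
Conditions: 4 (1.3 equiv), toluene, 110 °C, sealed tube
Reagents that add atoms: none
Why: This is a Danheiser benzannulation with a siloxyalkyne as ketenophile, a known route to resorcinol monosilyl ethers, applied here to a 3-alkoxycyclobutenone and a tertiary-alkyl alkyne. Heat opens 7 (4π electrocyclic) to vinylketene 8; the alkyne carbon remote from oxygen, made nucleophilic by the silyloxy group, attacks the ketene carbonyl carbon and the [2+2] closes to cyclobutenone 9 (bonds C7–C8 and C8a–C4a). A second 4π opening gives dienylketene 10, whose thermal disrotatory 6π electrocyclisation forms C6–C7 and closes ring A; tautomerisation of the cyclohexadienone gives the phenol. The only stereocentre on the path (C4a in racemic 9) is lost on ring opening, so nothing has to be controlled. The selectivity that matters is the orientation of the [2+2]: the polarised alkyne fixes it, which places the quaternary group between the hydroxyl (C7) and silyloxy (C8a) carbons and leaves the acetal oxygen at C5. The same polarity gives chemoselectivity, since the electron-poor ketene should ignore the unactivated vinyl group. A slight excess of 4 and acid-free glassware should limit ketene dimerisation and hydrolysis of either partner.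

Step 4
Reactants: 11 5-(methoxymethoxy)-2-(2-methylbut-3-en-2-yl)-3-[tri(propan-2-yl)silyloxy]phenol; 6 chloromethyl methyl ether
Product: 12 [3,5-bis(methoxymethoxy)-2-(2-methylbut-3-en-2-yl)phenoxy]tri(propan-2-yl)silane
Conditions: NaH, DMF, 0 °C; then 6, 0 °C to rt
Reagents that add atoms: none
Why: Williamson etherification of the hindered sodium phenoxide with a small, reactive electrophile. O7 receives the same base-stable acetal as O5, because an aryl silyl ether would not survive hydroxide in steps 11 and 12.

Step 5
Reactants: 12 [3,5-bis(methoxymethoxy)-2-(2-methylbut-3-en-2-yl)phenoxy]tri(propan-2-yl)silane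
Product: 13 3,5-bis(methoxymethoxy)-2-(2-methylbut-3-en-2-yl)phenol
Conditions: Bu4NF, THF, 0 °C; aq. NH4Cl
Reagents that add atoms: none
Why: Fluoride cleaves the aryl silyl ether (strong Si–F bond, phenoxide leaving group) and leaves acetals and alkenes untouched. O1–H is released as the only free phenol.

Step 6
Reactants: 13 3,5-bis(methoxymethoxy)-2-(2-methylbut-3-en-2-yl)phenol
Product: 15 2-hydroxy-4,6-bis(methoxymethoxy)-3-(2-methylbut-3-en-2-yl)benzaldehyde, via hydroxymethylphenol magnesium salt 14 (not isolated)
Conditions: MgCl2, Et3N, (CH2O)n, MeCN, reflux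
Reagents that add atoms: paraformaldehyde (formaldehyde), C=O
Why: Casnati–Skattebøl ortho-formylation: the magnesium phenoxide binds formaldehyde and delivers it through a six-membered transition state to the only free ortho carbon, C4a, and a second formaldehyde oxidises the benzylic alkoxide 14 by hydride transfer. C6 is para to the phenol and receives no such delivery. 2-tert-Alkylphenols are standard substrates, and the basic medium spares the acetals.

Step 7
Reactants: 15 2-hydroxy-4,6-bis(methoxymethoxy)-3-(2-methylbut-3-en-2-yl)benzaldehyde
Product: 16 2-(1-hydroxyethyl)-3,5-bis(methoxymethoxy)-6-(2-methylbut-3-en-2-yl)phenol (racemic)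
Conditions: MeMgBr (3 equiv), THF, −78 to 0 °C; aq. NH4Cl; used crude
Reagents that add atoms: methylmagnesium bromide, C[Mg]Br
Why: Grignard addition to the aldehyde after deprotonation of the phenol, hence the excess. The carbinol centre forms as a racemate without control, which does not matter because step 8 removes it.

Step 8
Reactants: 16 2-(1-hydroxyethyl)-3,5-bis(methoxymethoxy)-6-(2-methylbut-3-en-2-yl)phenol
Product: 17 1-[2-hydroxy-4,6-bis(methoxymethoxy)-3-(2-methylbut-3-en-2-yl)phenyl]ethan-1-one
Conditions: MnO2 (activated), CH2Cl2, rt
Reagents that add atoms: none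
Why: Manganese dioxide oxidises the electron-rich benzylic alcohol to the ketone, which is stabilised by the hydrogen bond to O1–H. Isolated alkenes and acetals are inert, and immediate use of crude 16 avoids its ionisation to an ortho-quinone methide.

Step 9
Reactants: 18 3-bromo-4,5-dihydroxybenzaldehyde; 6 chloromethyl methyl ether
Product: 19 3-bromo-4,5-bis(methoxymethoxy)benzaldehyde
Conditions: 6 (2.5 equiv in all), i-Pr2NEt (3 equiv), CH2Cl2, 0 °C to rt
Reagents that add atoms: chloromethyl methyl ether (second equivalent of 6, for the second hydroxyl), COCCl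
Why: Base-mediated O-alkylation of both catechol hydroxyls, one equivalent of the chloromethyl ether per hydroxyl; the aldehyde-activated phenoxides are alkylated cleanly at oxygen. Ring B becomes stable to the hydroxide and peroxide of steps 11 and 12.

Step 10
Reactants: 19 3-bromo-4,5-bis(methoxymethoxy)benzaldehyde
Product: 20 3,4-bis(methoxymethoxy)-5-(3-methylbut-2-en-1-yl)benzaldehyde
Conditions: tributyl(3-methylbut-2-en-1-yl)stannane, Pd(PPh3)4 (5 mol %), DMF, 100 °C; aq. KF work-up
Reagents that add atoms: tributyl(3-methylbut-2-en-1-yl)stannane, CCCC[Sn](CCCC)(CCCC)CC=C(C)C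
Why: Stille coupling: zerovalent palladium inserts into the C–Br bond, the allylstannane transmetalates, and reductive elimination from the allyl complex at its less substituted terminus gives the linear prenyl arene. Aldehyde and acetals are tolerated.

Step 11
Reactants: 17 1-[2-hydroxy-4,6-bis(methoxymethoxy)-3-(2-methylbut-3-en-2-yl)phenyl]ethan-1-one; 20 3,4-bis(methoxymethoxy)-5-(3-methylbut-2-en-1-yl)benzaldehyde
Product: 21 (2E)-1-[2-hydroxy-4,6-bis(methoxymethoxy)-3-(2-methylbut-3-en-2-yl)phenyl]-3-[3,4-bis(methoxymethoxy)-5-(3-methylbut-2-en-1-yl)phenyl]prop-2-en-1-one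
Conditions: KOH, EtOH–H2O, rt
Reagents that add atoms: none
Why: Claisen–Schmidt condensation: the enolate of 17 adds to the non-enolisable aldehyde 20 and E1cB loss of water gives the thermodynamically favoured E-enone. The acetals are stable to hydroxide.

Step 12
Reactants: 21 (2E)-1-[2-hydroxy-4,6-bis(methoxymethoxy)-3-(2-methylbut-3-en-2-yl)phenyl]-3-[3,4-bis(methoxymethoxy)-5-(3-methylbut-2-en-1-yl)phenyl]prop-2-en-1-one
Product: 23 3-hydroxy-5,7-bis(methoxymethoxy)-2-[3,4-bis(methoxymethoxy)-5-(3-methylbut-2-en-1-yl)phenyl]-8-(2-methylbut-3-en-2-yl)-4H-chromen-4-one, via trans-dihydroflavonol 22 (not isolated)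
Conditions: 30% aq. H2O2, NaOH, MeOH, 0 °C to rt
Reagents that add atoms: hydrogen peroxide, OO
Why: Algar–Flynn–Oyamada oxidation: the O1 phenoxide closes onto the β-carbon (C2) while the α-carbon is oxygenated by hydroperoxide, giving the dihydroflavonol 22, which alkaline peroxide dehydrogenates to the flavonol. 22 forms as the racemic, thermodynamically preferred 2,3-trans isomer and both centres then vanish. Unactivated alkenes do not react with nucleophilic peroxide.

Step 13
Reactants: 23 3-hydroxy-5,7-bis(methoxymethoxy)-2-[3,4-bis(methoxymethoxy)-5-(3-methylbut-2-en-1-yl)phenyl]-8-(2-methylbut-3-en-2-yl)-4H-chromen-4-one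
Product: 24 2-[3,4-dihydroxy-5-(3-methylbut-2-en-1-yl)phenyl]-3,5,7-trihydroxy-8-(2-methylbut-3-en-2-yl)-4H-chromen-4-one
Conditions: 3 M aq. HCl, MeOH, rt to 40 °C, monitored and stopped at completion, under argon
Reagents that add atoms: none
Why: Acid-catalysed acetal exchange with methanol removes the four phenolic methoxymethyl groups, the carbonyl-activated C5 acetal first. Low temperature and short time should keep addition of the phenols to the two allyl groups slower than deprotection.

## Compound list

1 | methyl 2,2-dimethylbut-3-enoate | COC(=O)C(C)(C)C=C | starting material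
2 | lithium 1,1-dibromo-3,3-dimethylpenta-1,4-dien-2-olate (formed in the flask) | [Li+].[O-]C(=C(Br)Br)C(C)(C)C=C | intermediate
3 | lithium 3,3-dimethylpent-4-en-1-yn-1-olate (formed in the flask) | [Li+].[O-]C#CC(C)(C)C=C | intermediate
4 | [(3,3-dimethylpent-4-en-1-yn-1-yl)oxy]tri(propan-2-yl)silane | C=CC(C)(C)C#CO[Si](C(C)C)(C(C)C)C(C)C | intermediate
5 | cyclobutane-1,3-dione | O=C1CC(=O)C1 | starting material
6 | chloromethyl methyl ether | COCCl | starting material
7 | 3-(methoxymethoxy)cyclobut-2-en-1-one | COCOC1=CC(=O)C1 | intermediate
8 | 3-(methoxymethoxy)buta-1,3-dien-1-one (formed in the flask) | C=C(OCOC)C=C=O | intermediate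
9 | 4-[1-(methoxymethoxy)ethenyl]-2-(2-methylbut-3-en-2-yl)-3-[tri(propan-2-yl)silyloxy]cyclobut-2-en-1-one (racemic, formed in the flask) | O=C1C(C(C)(C)C=C)=C(O[Si](C(C)C)(C(C)C)C(C)C)C1C(=C)OCOC | intermediate
10 | (3E)-5-(methoxymethoxy)-2-(2-methylbut-3-en-2-yl)-3-[tri(propan-2-yl)silyloxy]hexa-1,3,5-trien-1-one (formed in the flask) | O=C=C(C(C)(C)C=C)/C(O[Si](C(C)C)(C(C)C)C(C)C)=C\C(=C)OCOC | intermediate
11 | 5-(methoxymethoxy)-2-(2-methylbut-3-en-2-yl)-3-[tri(propan-2-yl)silyloxy]phenol | Oc1cc(OCOC)cc(O[Si](C(C)C)(C(C)C)C(C)C)c1C(C)(C)C=C | intermediate
12 | [3,5-bis(methoxymethoxy)-2-(2-methylbut-3-en-2-yl)phenoxy]tri(propan-2-yl)silane | C=CC(C)(C)c1c(OCOC)cc(OCOC)cc1O[Si](C(C)C)(C(C)C)C(C)C | intermediate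
13 | 3,5-bis(methoxymethoxy)-2-(2-methylbut-3-en-2-yl)phenol | Oc1cc(OCOC)cc(OCOC)c1C(C)(C)C=C | intermediate
14 | 2-(hydroxymethyl)-3,5-bis(methoxymethoxy)-6-(2-methylbut-3-en-2-yl)phenol (present as its magnesium salt, formed in the flask) | OCc1c(O)c(C(C)(C)C=C)c(OCOC)cc1OCOC | intermediate
15 | 2-hydroxy-4,6-bis(methoxymethoxy)-3-(2-methylbut-3-en-2-yl)benzaldehyde | O=Cc1c(O)c(C(C)(C)C=C)c(OCOC)cc1OCOC | intermediate
16 | 2-(1-hydroxyethyl)-3,5-bis(methoxymethoxy)-6-(2-methylbut-3-en-2-yl)phenol (racemic) | CC(O)c1c(O)c(C(C)(C)C=C)c(OCOC)cc1OCOC | intermediate
17 | 1-[2-hydroxy-4,6-bis(methoxymethoxy)-3-(2-methylbut-3-en-2-yl)phenyl]ethan-1-one | CC(=O)c1c(O)c(C(C)(C)C=C)c(OCOC)cc1OCOC | intermediate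
18 | 3-bromo-4,5-dihydroxybenzaldehyde | O=Cc1cc(O)c(O)c(Br)c1 | starting material
19 | 3-bromo-4,5-bis(methoxymethoxy)benzaldehyde | O=Cc1cc(Br)c(OCOC)c(OCOC)c1 | intermediate
20 | 3,4-bis(methoxymethoxy)-5-(3-methylbut-2-en-1-yl)benzaldehyde | O=Cc1cc(CC=C(C)C)c(OCOC)c(OCOC)c1 | intermediate
21 | (2E)-1-[2-hydroxy-4,6-bis(methoxymethoxy)-3-(2-methylbut-3-en-2-yl)phenyl]-3-[3,4-bis(methoxymethoxy)-5-(3-methylbut-2-en-1-yl)phenyl]prop-2-en-1-one | COCOc1cc(OCOC)c(C(=O)/C=C/c2cc(CC=C(C)C)c(OCOC)c(OCOC)c2)c(O)c1C(C)(C)C=C | intermediate
22 | trans-3-hydroxy-5,7-bis(methoxymethoxy)-2-[3,4-bis(methoxymethoxy)-5-(3-methylbut-2-en-1-yl)phenyl]-8-(2-methylbut-3-en-2-yl)-2,3-dihydro-4H-chromen-4-one (racemic, 2R,3R enantiomer drawn, formed in the flask) | O=C1c2c(OCOC)cc(OCOC)c(C(C)(C)C=C)c2O[C@H](c2cc(OCOC)c(OCOC)c(CC=C(C)C)c2)[C@H]1O | intermediate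
23 | 3-hydroxy-5,7-bis(methoxymethoxy)-2-[3,4-bis(methoxymethoxy)-5-(3-methylbut-2-en-1-yl)phenyl]-8-(2-methylbut-3-en-2-yl)-4H-chromen-4-one | C=CC(C)(C)c1c(OCOC)cc(OCOC)c2c(=O)c(O)c(-c3cc(OCOC)c(OCOC)c(CC=C(C)C)c3)oc12 | intermediate
24 | 2-[3,4-dihydroxy-5-(3-methylbut-2-en-1-yl)phenyl]-3,5,7-trihydroxy-8-(2-methylbut-3-en-2-yl)-4H-chromen-4-one | C=CC(C)(C)c1c(O)cc(O)c2c(=O)c(O)c(-c3cc(O)c(O)c(CC=C(C)C)c3)oc12 | target

## Step count and least certain steps

Total: 13 steps. Longest linear sequence: 10 steps (1, 3, 4, 5, 6, 7, 8, 11, 12, 13).

**Step 3 (key step).** The most likely failure is slow capture of the vinylketene by the alkyne, whose reacting carbon is neopentyl-like. Ketene dimerisation, oligomerisation or loss of the acetal from the vinylogous ester would then outrun the [2+2]. The alkoxy group may also raise the temperature needed for ring opening of 7 beyond what the siloxyalkyne tolerates, and the product phenol could be acylated by surplus ketene. The fallback gives up the ring construction and makes the aryl–quaternary carbon bond by aromatic Claisen rearrangement. It sets out from chloromethyl methyl ether 6 and commercial benzene-1,3,5-triol F1. Two of the three hydroxyls are acetalised (6, i-Pr2NEt, statistical) to give 3,5-bis(methoxymethoxy)phenol F2. O-Alkylation with 1-bromo-3-methylbut-2-ene (K2CO3, acetone) gives 1,3-bis(methoxymethoxy)-5-[(3-methylbut-2-en-1-yl)oxy]benzene F3. Heating (N,N-diethylaniline, about 190 °C) moves the allyl group with inversion to either of the two equivalent ortho carbons. The fallback comes back to the route at 13 and replaces steps 1 to 5. Its own weakness would be a further shift to the para carbon.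

**Step 12.** The likely failure is ring closure at the α-carbon (five-membered) instead of the β-carbon, a pathway that an ortho substituent next to the ketone (here the C5 acetal) is known to favour. Retro-aldol cleavage of the enone in alkaline peroxide is a second risk. The fallback separates ring closure from oxygenation and sets out from 21. Oxa-Michael closure (NaOAc, EtOH, reflux) gives the racemic flavanone 5,7-bis(methoxymethoxy)-2-[3,4-bis(methoxymethoxy)-5-(3-methylbut-2-en-1-yl)phenyl]-8-(2-methylbut-3-en-2-yl)-2,3-dihydro-4H-chromen-4-one F4. Dehydrogenation (DDQ, dioxane, 80 °C) gives the corresponding flavone, 5,7-bis(methoxymethoxy)-2-[3,4-bis(methoxymethoxy)-5-(3-methylbut-2-en-1-yl)phenyl]-8-(2-methylbut-3-en-2-yl)-4H-chromen-4-one F5. Lithiation at C3 (LiN(i-Pr)2, THF, −78 °C) and trapping with B(OMe)3 give dimethyl {5,7-bis(methoxymethoxy)-2-[3,4-bis(methoxymethoxy)-5-(3-methylbut-2-en-1-yl)phenyl]-8-(2-methylbut-3-en-2-yl)-4-oxo-4H-chromen-3-yl}boronate F6, which is oxidised in the same flask (H2O2, aq. NaHCO3, 0 °C). The fallback comes back at 23. Its own weakness would be hydride abstraction by the quinone at the doubly activated CH2 of the prenyl group.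

**Step 1.** The likely failure is slow addition of LiCHBr2 to the ester carbonyl next to a quaternary carbon, or incomplete rearrangement, so that unreacted ester or ketone-derived material is silylated instead of the ynolate. The fallback reaches the ynolate by oxidation of an acetylide and sets out from 1. Reduction (i-Bu2AlH, CH2Cl2, −78 °C) gives 2,2-dimethylbut-3-enal F7. Ohira–Bestmann homologation (dimethyl (1-diazo-2-oxopropyl)phosphonate, K2CO3, MeOH) gives 3,3-dimethylpent-4-en-1-yne F8. Deprotonation (n-BuLi) and oxygen transfer from LiOOt-Bu give ynolate 3, which is silylated as in step 1. The fallback comes back at 3 and so at 4.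

**Step 13.** The likely failure is acid-catalysed addition of the 4'-hydroxyl to the prenyl group or of the 7-hydroxyl to the dimethylallyl group before the last acetal has gone, or incomplete cleavage if conditions are kept too mild. The fallback avoids protic acid and sets out from 23. Acetal-to-silyl-ether exchange (Me3SiOTf, 2,2'-bipyridyl, MeCN, 0 °C) converts the four acetals and the 3-hydroxyl into the pentakis(trimethylsilyl) ether 3,5,7-tris(trimethylsilyloxy)-2-[3,4-bis(trimethylsilyloxy)-5-(3-methylbut-2-en-1-yl)phenyl]-8-(2-methylbut-3-en-2-yl)-4H-chromen-4-one F9. Brief methanolysis (MeOH, catalytic K2CO3, 0 °C, under argon) removes the silyl groups. The fallback comes back at 24.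

## Further compounds

F1 | step 3 | benzene-1,3,5-triol | Oc1cc(O)cc(O)c1
F2 | step 3 | 3,5-bis(methoxymethoxy)phenol | COCOc1cc(O)cc(OCOC)c1
F3 | step 3 | 1,3-bis(methoxymethoxy)-5-[(3-methylbut-2-en-1-yl)oxy]benzene | COCOc1cc(OCOC)cc(OCC=C(C)C)c1
F4 | step 12 | 5,7-bis(methoxymethoxy)-2-[3,4-bis(methoxymethoxy)-5-(3-methylbut-2-en-1-yl)phenyl]-8-(2-methylbut-3-en-2-yl)-2,3-dihydro-4H-chromen-4-one (racemic) | C=CC(C)(C)c1c(OCOC)cc(OCOC)c2c1OC(c1cc(OCOC)c(OCOC)c(CC=C(C)C)c1)CC2=O
F5 | step 12 | 5,7-bis(methoxymethoxy)-2-[3,4-bis(methoxymethoxy)-5-(3-methylbut-2-en-1-yl)phenyl]-8-(2-methylbut-3-en-2-yl)-4H-chromen-4-one | C=CC(C)(C)c1c(OCOC)cc(OCOC)c2c(=O)cc(-c3cc(OCOC)c(OCOC)c(CC=C(C)C)c3)oc12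
F6 | step 12 | dimethyl {5,7-bis(methoxymethoxy)-2-[3,4-bis(methoxymethoxy)-5-(3-methylbut-2-en-1-yl)phenyl]-8-(2-methylbut-3-en-2-yl)-4-oxo-4H-chromen-3-yl}boronate | C=CC(C)(C)c1c(OCOC)cc(OCOC)c2c(=O)c(B(OC)OC)c(-c3cc(OCOC)c(OCOC)c(CC=C(C)C)c3)oc12
F7 | step 1 | 2,2-dimethylbut-3-enal | C=CC(C)(C)C=O
F8 | step 1 | 3,3-dimethylpent-4-en-1-yne | C#CC(C)(C)C=C
F9 | step 13 | 3,5,7-tris(trimethylsilyloxy)-2-[3,4-bis(trimethylsilyloxy)-5-(3-methylbut-2-en-1-yl)phenyl]-8-(2-methylbut-3-en-2-yl)-4H-chromen-4-one | C=CC(C)(C)c1c(O[Si](C)(C)C)cc(O[Si](C)(C)C)c2c(=O)c(O[Si](C)(C)C)c(-c3cc(O[Si](C)(C)C)c(O[Si](C)(C)C)c(CC=C(C)C)c3)oc12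
A1 | alternative 1 | 1-[2,4-bis(methoxymethoxy)-6-[(3-methylbut-2-en-1-yl)oxy]phenyl]-2-(methoxymethoxy)-3-[3,4-bis(methoxymethoxy)-5-(3-methylbut-2-en-1-yl)phenyl]propane-1,3-dione | COCOc1cc(OCOC)c(C(=O)C(OCOC)C(=O)c2cc(CC=C(C)C)c(OCOC)c(OCOC)c2)c(OCC=C(C)C)c1
A2 | alternative 1 | 3,5,7-tris(methoxymethoxy)-2-[3,4-bis(methoxymethoxy)-5-(3-methylbut-2-en-1-yl)phenyl]-8-(2-methylbut-3-en-2-yl)-4H-chromen-4-one | COCOc1cc(OCOC)c2c(=O)c(OCOC)c(-c3cc(CC=C(C)C)c(OCOC)c(OCOC)c3)oc2c1C(C)(C)C=C
A3 | alternative 2 | 6-(2,2-dimethylbut-3-en-1-yl)-4-(methoxymethoxy)-2H-pyran-2-one | C=CC(C)(C)CC1=CC(OCOC)=CC(=O)O1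
A4 | alternative 2 | methyl (2E)-3-(methoxymethoxy)-7,7-dimethyl-5-oxonona-2,8-dienoate | COC(=O)/C=C(/OCOC)CC(=O)CC(C)(C)C=C
A5 | alternative 2 | 5-(methoxymethoxy)-2-(2-methylbut-3-en-2-yl)benzene-1,3-diol | Oc1cc(OCOC)cc(O)c1C(C)(C)C=C
A6 | alternative 3 | 2-acetyl-3,5-bis(methoxymethoxy)phenyl tert-butyl carbonate | CC(=O)c1c(OCOC)cc(OCOC)cc1OC(=O)OC(C)(C)C
A7 | alternative 3 | 3,5-bis(methoxymethoxy)-6-(propan-2-ylidene)cyclohexa-2,4-dien-1-one | CC(C)=C1C(=O)C=C(OCOC)C=C1OCOC
A8 | alternative 3 | 3,5-bis(methoxymethoxy)-2-(2-methylbut-3-en-2-yl)phenol | Oc1cc(OCOC)cc(OCOC)c1C(C)(C)C=C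
A9 | alternative 3 | 3,5-bis(methoxymethoxy)-2-(prop-1-en-2-yl)phenol | C=C(C)c1c(O)cc(OCOC)cc1OCOC
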